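Rings: A is the terminal 3,5-dihydroxyphenyl ring and B the central ring. C, D and E follow outward along each of two identical arms (eight phloroglucinol units, 19 OH, five aryl ether bridges, two biaryl bonds).
Enabling feature: ring A is a 1,3,5-trioxygenated benzene whose C1 oxygen sits on C1 of ring B, a carbon shielded by the aryloxy groups at C2 and C6 of ring B. That oxygen therefore receives a slim O–C≡CH unit, and ring A is grown on it instead of being attached as an aryl group.
Cuts, in retrosynthetic order: all O-alkyl bonds; C1–C6, C2–C3 and C3–C4 of ring A (benzannulation of the ring B ethynyl ether with 3-ethoxycyclobutenone); the O–C≡C bond (trichloroethylene); both B–O–C bridges (SNAr on 2,6-difluoro-4-methoxybenzaldehyde, CHO standing for the later C1–OH); the C–O–D bridge (Ullmann-type coupling); the D–E bond (Ullmann homocoupling).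
Forward order: D–E biaryl, oxygenation of ring D at C3 (formylation, Baeyer–Villiger), ring C, two arms onto ring B, CHO to OH, ynol ether, ring A (the only ring built), global dealkylation.
Stereochemistry: the target has no stereocentre, and the D–E axes are not stereogenic because ring E is symmetric about the axis, so nothing has to be controlled.

Key step: step 13

Remark: Ar7 = 4-methoxy-2,6-bis{4-[(2,2',4,4',6,6'-hexamethoxybiphenyl-3-yl)oxy]-2,6-dimethoxyphenoxy}phenyl, that is rings B, C, C', D, D', E and E' with all seventeen remaining oxygens methylated. Ring A numbering: C1 bears the oxygen to ring B, C3 the new hydroxyl, C5 the ethoxy group.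
Assumption: every compound marked as starting material in the list is taken as commercial (ethoxyacetylene as its hexane solution).

Step 1
Reactants: 1 1,3,5-trimethoxybenzene
Product: 2 2-iodo-1,3,5-trimethoxybenzene
Conditions: NIS (1.0 equiv), MeCN, rt, dark
Reagents that add atoms: N-iodosuccinimide, O=C1CCC(=O)N1I
Why: Electrophilic aromatic iodination of a strongly activated arene with three equivalent CH positions should stop after one iodine when the reagent is limiting.

Step 2
Reactants: 2 2-iodo-1,3,5-trimethoxybenzene (two molecules)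
Product: 3 2,2',4,4',6,6'-hexamethoxybiphenyl (rings D and E)
Conditions: activated Cu bronze (excess), DMF, 150 °C, argon
Reagents that add atoms: none
Why: The classical Ullmann homocoupling tolerates two ortho-methoxy groups on each partner and makes the tetra-ortho-substituted D–E bond without any cross-coupling selectivity problem.

Step 3
Reactants: 3 2,2',4,4',6,6'-hexamethoxybiphenyl
Product: 5 2,2',4,4',6,6'-hexamethoxybiphenyl-3-carbaldehyde, via iminium salt 4 (not isolated)
Conditions: POCl3 (1.0 equiv), DMF, ClCH2CH2Cl, 0 °C → rt; then ice–water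
Reagents that add atoms: N,N-dimethylformamide, CN(C)C=O; water, O
Why: Vilsmeier–Haack formylation attacks one of four equivalent CH positions flanked by two methoxy groups; the reagent is kept limiting so that the monoaldehyde should dominate, and unreacted 3 is recovered and recycled.

Step 4
Reactants: 5 2,2',4,4',6,6'-hexamethoxybiphenyl-3-carbaldehyde
Product: 7 2,2',4,4',6,6'-hexamethoxybiphenyl-3-ol, via aryl formate 6 (not isolated)
Conditions: mCPBA (1.2 equiv), CH2Cl2, 0 °C → rt; then K2CO3 (cat.), MeOH, rt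
Reagents that add atoms: meta-chloroperoxybenzoic acid, OOC(=O)c1cccc(Cl)c1
Why: In this Baeyer–Villiger (Dakin-type) oxidation the electron-rich aryl group migrates in the Criegee adduct to give the aryl formate, which mild methanolysis cleaves to the ring D phenol.

Step 5
Reactants: 8 4-bromo-2,6-dimethoxyphenol
Product: 9 2-(benzyloxy)-5-bromo-1,3-dimethoxybenzene
Conditions: BnBr, K2CO3, DMF, rt
Reagents that add atoms: benzyl bromide, BrCc1ccccc1
Why: Williamson etherification masks the ring C oxygen that will later attack ring B with a group removable by hydrogenolysis beside methyl ethers.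

Step 6
Reactants: 7 2,2',4,4',6,6'-hexamethoxybiphenyl-3-ol; 9 2-(benzyloxy)-5-bromo-1,3-dimethoxybenzene
Product: 10 3-[4-(benzyloxy)-3,5-dimethoxyphenoxy]-2,2',4,4',6,6'-hexamethoxybiphenyl (rings C, D, E)
Conditions: CuI (10 mol %), picolinic acid (20 mol %), K3PO4 (2 equiv), DMSO, 100 °C, argon
Reagents that add atoms: none
Why: The Ullmann-type diaryl ether coupling with CuI and picolinic acid is suited to di-ortho-substituted phenols, and here the hindered ring D oxygen meets the bromide at C4 of ring C, which has only hydrogens beside it.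

Step 7
Reactants: 10 3-[4-(benzyloxy)-3,5-dimethoxyphenoxy]-2,2',4,4',6,6'-hexamethoxybiphenyl
Product: 11 4-[(2,2',4,4',6,6'-hexamethoxybiphenyl-3-yl)oxy]-2,6-dimethoxyphenol (arm phenol)
Conditions: H2 (1 atm), Pd/C, EtOAc–MeOH, rt
Reagents that add atoms: none
Why: Catalytic hydrogenolysis cleaves only the benzylic C–O bond, since methyl ethers, the diaryl ether and the biaryl are inert.

Step 8
Reactants: 11 arm phenol (2.2 equiv); 12 2,6-difluoro-4-methoxybenzaldehyde
Product: 14 seven-ring aldehyde Ar7–CHO, via monoether 13 (not isolated)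
Conditions: K2CO3, DMAc, 130 °C, argon
Reagents that add atoms: none
Why: In this twofold SNAr each fluorine lies ortho to the formyl group, which stabilises the Meisenheimer adduct, while the methoxy group and the first aryloxy group are meta to the carbon attacked and do not oppose the addition by resonance.

Step 9
Reactants: 14 seven-ring aldehyde Ar7–CHO
Product: 16 seven-ring phenol Ar7–OH, via seven-ring formate 15 (not isolated)
Conditions: mCPBA (1.3 equiv), CH2Cl2, 0 °C → rt; then K2CO3 (cat.), MeOH, rt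
Reagents that add atoms: meta-chloroperoxybenzoic acid, OOC(=O)c1cccc(Cl)c1
Why: Baeyer–Villiger oxidation with migration of the trioxygenated ring B places the oxygen on C1 between the two aryloxy groups without any intermolecular C–O bond formation at that crowded carbon.

Step 10
Reactants: 16 seven-ring phenol Ar7–OH; 17 trichloroethylene
Product: 19 (E)-1,2-dichlorovinyl ether Ar7–O–C(Cl)=CHCl, via dichloroacetylene 18 (not isolated)
Conditions: 17 (2 equiv), K2CO3, DMF, 70 °C
Reagents that add atoms: none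
Why: In this known O-dichlorovinylation of phenols the base takes HCl from trichloroethylene, and the hindered phenoxide adds anti to the transient linear dichloroacetylene, which sets the E geometry.

Step 11
Reactants: 19 (E)-1,2-dichlorovinyl ether Ar7–O–C(Cl)=CHCl
Product: 22 ethynyl ether Ar7–O–C≡CH, via chloroethynyl ether 20 (not isolated), via lithium acetylide 21 (not isolated)
Conditions: n-BuLi (2.2 equiv), THF, −78 → −40 °C; then H2O, −78 °C → rt; base-washed glassware
Reagents that add atoms: none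
Why: Deprotonation of the vinylic CH and loss of LiCl give the chloroalkyne, chlorine–lithium exchange gives the acetylide and water protonates it (the standard dichlorovinyl ether route to ynol ethers), all of which should be faster at −78 °C than ortho-lithiation of the methoxyarenes.

Step 12
Reactants: 23 ethoxyacetylene; 24 acetone
Product: 26 3-ethoxycyclobut-2-en-1-one, via ketene 25 (not isolated)
Conditions: 24 pyrolysed in a hot-wire ketene generator (ca. 700 °C), gas stream passed into 23, CH2Cl2, 0 °C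
Reagents that add atoms: none
Why: In the [2+2] cycloaddition of ketene with the electron-rich alkyne the terminal alkyne carbon bonds to the ketene carbonyl carbon, which places the ethoxy group at C3 of the cyclobutenone.

Step 13
Reactants: 22 ethynyl ether Ar7–O–C≡CH; 26 3-ethoxycyclobut-2-en-1-one
Product: 31 eight-ring phenol 3-ethoxy-5-(Ar7-oxy)phenol, via vinylketene 27 (not isolated), via cyclobutenone adduct 28 (not isolated), via dienylketene 29 (not isolated), via cyclohexadienone 30 (not isolated)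
Conditions: 26 (4 equiv, added by syringe pump over 8 h), toluene (0.05 M in 22), 110 °C, argon; then K2CO3, MeOH, rt (frees any phenol acylated by surplus ketene)
Reagents that add atoms: none
Why: Heating opens 26 in a reversible 4π electrocyclic reaction to (1-ethoxyvinyl)ketene 27, whose carbonyl carbon is attacked by the nucleophilic terminal carbon of ynol ether 22 in a [2+2] cycloaddition that forms C2–C3 and C1–C6 of ring A and gives the 4-vinylcyclobutenone 28. A second 4π opening of 28 cleaves the bond between the carbonyl carbon and the sp3 carbon to give dienylketene 29, whose 6π electrocyclisation joins the ketene carbon to the CH2 terminus (C3–C4), so that ring A closes as a six-membered carbocycle in a pericyclic 6π mode and dienone 30 tautomerises to phenol 31. The closest known reaction type is the Danheiser benzannulation of cyclobutenones with alkoxy- and siloxyalkynes; an aryloxyalkyne carries the same polarisation and, lacking a β-hydrogen on the oxygen substituent, cannot decay by retro-ene loss of an alkene at this temperature. Only the isomer of 29 with the ketene and ethoxyvinyl groups cis on the central double bond can cyclise, and because the opening is reversible the other isomer is fed back through 28. No stereocentre remains, the single one of 28 being erased on ring opening. The selectivity needed is the orientation of the [2+2] step, which the oxygen lone pair of the O–C≡CH unit secures by polarising the alkyne, so that the aryloxy group ends up meta to both the new hydroxyl at C3 and the ethoxy group at C5, while slow addition of surplus 26 keeps 27 dilute enough to meet 22 rather than itself.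

Step 14
Reactants: 31 eight-ring phenol 3-ethoxy-5-(Ar7-oxy)phenol
Product: 32 target CNP0227063.0
Conditions: BBr3 (40 equiv), CH2Cl2, −78 °C → rt, argon; then H2O, 0 °C
Reagents that add atoms: none
Why: In this Lewis acid ether cleavage BBr3 binds each alkyl aryl ether oxygen and bromide removes the methyl or ethyl group by SN2, whereas the diaryl ether and biaryl bonds offer no sp3 carbon and persist, so hydrolysis should free all nineteen hydroxyls.

Compound list
1 | 1,3,5-trimethoxybenzene | COc1cc(OC)cc(OC)c1 | starting material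
2 | 2-iodo-1,3,5-trimethoxybenzene | COc1cc(OC)c(I)c(OC)c1 | intermediate
3 | 2,2',4,4',6,6'-hexamethoxybiphenyl | COc1cc(OC)c(-c2c(OC)cc(OC)cc2OC)c(OC)c1 | intermediate
4 | [(2,2',4,4',6,6'-hexamethoxybiphenyl-3-yl)methylidene]dimethylammonium dichlorophosphate (not isolated) | COc1cc(OC)c(-c2c(OC)cc(OC)cc2OC)c(OC)c1C=[N+](C)C.[O-]P(=O)(Cl)Cl | intermediate
5 | 2,2',4,4',6,6'-hexamethoxybiphenyl-3-carbaldehyde | COc1cc(OC)c(-c2c(OC)cc(OC)cc2OC)c(OC)c1C=O | intermediate
6 | 2,2',4,4',6,6'-hexamethoxybiphenyl-3-yl formate (not isolated) | COc1cc(OC)c(-c2c(OC)cc(OC)cc2OC)c(OC)c1OC=O | intermediate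
7 | 2,2',4,4',6,6'-hexamethoxybiphenyl-3-ol | COc1cc(OC)c(-c2c(OC)cc(OC)cc2OC)c(OC)c1O | intermediate
8 | 4-bromo-2,6-dimethoxyphenol | COc1cc(Br)cc(OC)c1O | starting material
9 | 2-(benzyloxy)-5-bromo-1,3-dimethoxybenzene | COc1cc(Br)cc(OC)c1OCc1ccccc1 | intermediate
10 | 3-[4-(benzyloxy)-3,5-dimethoxyphenoxy]-2,2',4,4',6,6'-hexamethoxybiphenyl | COc1cc(Oc2c(OC)cc(OC)c(-c3c(OC)cc(OC)cc3OC)c2OC)cc(OC)c1OCc1ccccc1 | intermediate
11 | 4-[(2,2',4,4',6,6'-hexamethoxybiphenyl-3-yl)oxy]-2,6-dimethoxyphenol (arm phenol) | COc1cc(Oc2c(OC)cc(OC)c(-c3c(OC)cc(OC)cc3OC)c2OC)cc(OC)c1O | intermediate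
12 | 2,6-difluoro-4-methoxybenzaldehyde | COc1cc(F)c(C=O)c(F)c1 | starting material
13 | 2-fluoro-4-methoxy-6-{4-[(2,2',4,4',6,6'-hexamethoxybiphenyl-3-yl)oxy]-2,6-dimethoxyphenoxy}benzaldehyde (not isolated) | O=Cc1c(F)cc(OC)cc1Oc1c(OC)cc(Oc2c(OC)cc(OC)c(-c3c(OC)cc(OC)cc3OC)c2OC)cc1OC | intermediate
14 | seven-ring aldehyde Ar7–CHO | O=Cc1c(Oc2c(OC)cc(Oc3c(OC)cc(OC)c(-c4c(OC)cc(OC)cc4OC)c3OC)cc2OC)cc(OC)cc1Oc1c(OC)cc(Oc2c(OC)cc(OC)c(-c3c(OC)cc(OC)cc3OC)c2OC)cc1OC | intermediate
15 | seven-ring formate Ar7–OCHO (not isolated) | O=COc1c(Oc2c(OC)cc(Oc3c(OC)cc(OC)c(-c4c(OC)cc(OC)cc4OC)c3OC)cc2OC)cc(OC)cc1Oc1c(OC)cc(Oc2c(OC)cc(OC)c(-c3c(OC)cc(OC)cc3OC)c2OC)cc1OC | intermediate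
16 | seven-ring phenol Ar7–OH | Oc1c(Oc2c(OC)cc(Oc3c(OC)cc(OC)c(-c4c(OC)cc(OC)cc4OC)c3OC)cc2OC)cc(OC)cc1Oc1c(OC)cc(Oc2c(OC)cc(OC)c(-c3c(OC)cc(OC)cc3OC)c2OC)cc1OC | intermediate
17 | trichloroethylene | ClC=C(Cl)Cl | starting material
18 | dichloroacetylene (not isolated) | ClC#CCl | intermediate
19 | (E)-1,2-dichlorovinyl ether Ar7–O–C(Cl)=CHCl | Cl/C=C(/Cl)Oc1c(Oc2c(OC)cc(Oc3c(OC)cc(OC)c(-c4c(OC)cc(OC)cc4OC)c3OC)cc2OC)cc(OC)cc1Oc1c(OC)cc(Oc2c(OC)cc(OC)c(-c3c(OC)cc(OC)cc3OC)c2OC)cc1OC | intermediate
20 | chloroethynyl ether Ar7–O–C≡C–Cl (not isolated) | ClC#COc1c(Oc2c(OC)cc(Oc3c(OC)cc(OC)c(-c4c(OC)cc(OC)cc4OC)c3OC)cc2OC)cc(OC)cc1Oc1c(OC)cc(Oc2c(OC)cc(OC)c(-c3c(OC)cc(OC)cc3OC)c2OC)cc1OC | intermediate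
21 | lithium acetylide Ar7–O–C≡C–Li (not isolated) | [Li]C#COc1c(Oc2c(OC)cc(Oc3c(OC)cc(OC)c(-c4c(OC)cc(OC)cc4OC)c3OC)cc2OC)cc(OC)cc1Oc1c(OC)cc(Oc2c(OC)cc(OC)c(-c3c(OC)cc(OC)cc3OC)c2OC)cc1OC | intermediate
22 | ethynyl ether Ar7–O–C≡CH | C#COc1c(Oc2c(OC)cc(Oc3c(OC)cc(OC)c(-c4c(OC)cc(OC)cc4OC)c3OC)cc2OC)cc(OC)cc1Oc1c(OC)cc(Oc2c(OC)cc(OC)c(-c3c(OC)cc(OC)cc3OC)c2OC)cc1OC | intermediate
23 | ethoxyacetylene | CCOC#C | starting material
24 | acetone | CC(C)=O | starting material
25 | ketene (not isolated) | C=C=O | intermediate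
26 | 3-ethoxycyclobut-2-en-1-one | CCOC1=CC(=O)C1 | intermediate
27 | (1-ethoxyvinyl)ketene, 3-ethoxybuta-1,3-dien-1-one (not isolated) | C=C(OCC)C=C=O | intermediate
28 | 3-(Ar7-oxy)-4-(1-ethoxyvinyl)cyclobut-2-en-1-one, racemic (not isolated) | C=C(OCC)C1C(=O)C=C1Oc1c(Oc2c(OC)cc(Oc3c(OC)cc(OC)c(-c4c(OC)cc(OC)cc4OC)c3OC)cc2OC)cc(OC)cc1Oc1c(OC)cc(Oc2c(OC)cc(OC)c(-c3c(OC)cc(OC)cc3OC)c2OC)cc1OC | intermediate
29 | 3-(Ar7-oxy)-5-ethoxyhexa-1,3,5-trien-1-one, ketene and ethoxyvinyl groups cis on the central double bond (not isolated) | C=C(OCC)/C=C(C=C=O)/Oc1c(Oc2c(OC)cc(Oc3c(OC)cc(OC)c(-c4c(OC)cc(OC)cc4OC)c3OC)cc2OC)cc(OC)cc1Oc1c(OC)cc(Oc2c(OC)cc(OC)c(-c3c(OC)cc(OC)cc3OC)c2OC)cc1OC | intermediate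
30 | 3-(Ar7-oxy)-5-ethoxycyclohexa-2,4-dien-1-one (not isolated) | CCOC1=CC(=CC(=O)C1)Oc1c(Oc2c(OC)cc(Oc3c(OC)cc(OC)c(-c4c(OC)cc(OC)cc4OC)c3OC)cc2OC)cc(OC)cc1Oc1c(OC)cc(Oc2c(OC)cc(OC)c(-c3c(OC)cc(OC)cc3OC)c2OC)cc1OC | intermediate
31 | eight-ring phenol 3-ethoxy-5-(Ar7-oxy)phenol | CCOc1cc(O)cc(c1)Oc1c(Oc2c(OC)cc(Oc3c(OC)cc(OC)c(-c4c(OC)cc(OC)cc4OC)c3OC)cc2OC)cc(OC)cc1Oc1c(OC)cc(Oc2c(OC)cc(OC)c(-c3c(OC)cc(OC)cc3OC)c2OC)cc1OC | intermediate
32 | CNP0227063.0 (free eight-ring polyphenol) | Oc1cc(O)cc(Oc2c(Oc3c(O)cc(Oc4c(O)cc(O)c(-c5c(O)cc(O)cc5O)c4O)cc3O)cc(O)cc2Oc2c(O)cc(Oc3c(O)cc(O)c(-c4c(O)cc(O)cc4O)c3O)cc2O)c1 | target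

Total step count: 14. Longest linear sequence: 12 steps (1–4, 6–11, 13, 14).

Steps most likely to fail

First, step 13. The vinylogous-ester stabilisation of 26 slows its ring opening. Self-condensation of the vinylketene and thermal oligomerisation of the aryloxyalkyne may therefore outrun the cycloaddition. The fallback sets out from 16 and returns at 32, and it attaches ring A as a preformed aryl group. Phenol 16 is coupled with 1-iodo-3,5-dimethoxybenzene under CuI, picolinic acid and K3PO4 in DMSO at 120 °C (Ullmann-type ether synthesis) to give the fully O-methylated eight-ring ether F1. BBr3 in CH2Cl2 followed by water then cleaves its nineteen methyl ethers to 32.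

Second, step 11. The terminal aryloxyalkyne may oligomerise or be hydrated during concentration and chromatography, and surplus n-BuLi may lithiate a methoxyarene ring. The fallback sets out from 19 and returns at 22, and it carries the alkyne in silyl-protected form. Compound 19 is treated with n-BuLi as before, but acetylide 21 is trapped with Me3SiCl to give the trimethylsilylethynyl ether F2, which can be purified and stored. n-Bu4NF in wet THF at 0 °C releases 22 just before use, and 22 is filtered through basic alumina and taken into step 13 as a solution.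

Third, step 14. Eighteen ether cleavages must all go to completion while boron aryloxides precipitate, and the free polyphenol may be air-oxidised during purification. The fallback sets out from 31 and returns at 32, and it moves the purification to a protected derivative. The crude product of the BBr3 cleavage is peracetylated with Ac2O and pyridine to give the nonadecaacetate F3. This derivative is neutral, air-stable and separable on silica from incompletely cleaved material. Acid-catalysed methanolysis (AcCl cat., degassed MeOH, argon) then removes the acetyl groups to give 32.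

Further compounds
F1 | step 13 | fully O-methylated eight-ring ether, 1,3-dimethoxy-5-(Ar7-oxy)benzene | COc1cc(OC)cc(c1)Oc1c(Oc2c(OC)cc(Oc3c(OC)cc(OC)c(-c4c(OC)cc(OC)cc4OC)c3OC)cc2OC)cc(OC)cc1Oc1c(OC)cc(Oc2c(OC)cc(OC)c(-c3c(OC)cc(OC)cc3OC)c2OC)cc1OC
F2 | step 11 | trimethylsilylethynyl ether Ar7–O–C≡C–SiMe3 | C[Si](C)(C)C#COc1c(Oc2c(OC)cc(Oc3c(OC)cc(OC)c(-c4c(OC)cc(OC)cc4OC)c3OC)cc2OC)cc(OC)cc1Oc1c(OC)cc(Oc2c(OC)cc(OC)c(-c3c(OC)cc(OC)cc3OC)c2OC)cc1OC
F3 | step 14 | nonadecaacetate of 32 | CC(=O)Oc1cc(OC(C)=O)cc(Oc2c(Oc3c(OC(C)=O)cc(Oc4c(OC(C)=O)cc(OC(C)=O)c(-c5c(OC(C)=O)cc(OC(C)=O)cc5OC(C)=O)c4OC(C)=O)cc3OC(C)=O)cc(OC(C)=O)cc2Oc2c(OC(C)=O)cc(Oc3c(OC(C)=O)cc(OC(C)=O)c(-c4c(OC(C)=O)cc(OC(C)=O)cc4OC(C)=O)c3OC(C)=O)cc2OC(C)=O)c1
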